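## Retrosynthetic overview

- Target 7 is cut at the aryl–CH2 bond: an allyl–aryl coupling joins arylboronate 6 to the primary allylic acetate of the C10 diacetate 2.
- Diacetate 2 comes from (E)-β-ocimene 1 in one oxidative step that makes both C–O bonds. The C4–OAc bond is the stereogenic acetate of the target; the C1–OAc bond becomes the leaving group for the coupling.
- Boronate acid 6 comes from commercial boronate aldehyde 3 by Z-selective olefination with 4 and saponification, done before any acetate is in the molecule.
- No ring is formed; the benzene ring is bought with 3.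

Assumption: (E)-β-ocimene of at least 95% isomeric purity is used (technical isomer mixtures are fractionally distilled first).

Ligand A is the unlike diastereomer of 4-tert-butyl-2-{2-[(4-methylphenyl)sulfinyl]phenyl}-4,5-dihydro-1,3-oxazole, an aryl sulfoxide–oxazoline N,S chelate. Its sense of induction is established on the first run.

## Route

Step 1
Reactants: 1 (E)-β-ocimene, (3E)-3,7-dimethylocta-1,3,6-triene
Product: 2 (2E,4R)-3,7-dimethylocta-2,6-diene-1,4-diyl diacetate
Conditions: Pd(OAc)2 (5 mol%), ligand A (6 mol%, the enantiomer that gives the 4R diacetate), 2,6-dimethyl-1,4-benzoquinone (1.2 equiv), AcOH (5 equiv), LiOAc (20 mol%), 1,4-dioxane, 25 °C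
Reagents that add atoms: acetic acid, CC(=O)O
Why: Proposed new method: an enantioselective, ligand-controlled version of the palladium/benzoquinone oxidative 1,4-diacetoxylation of 1,3-dienes; acetate adds to the unsubstituted C1 of the diene bound to divalent palladium to give a syn,syn η3-allyl complex over C2–C4, the quinone then triggers the second C–O bond formation at C4, distal to the electron-withdrawing acetoxymethyl group (so 1,4 and not 1,2, and the same diacetate results whichever terminus is attacked first), the two allyl faces equilibrate through reversible acetoxypalladation and the chiral N,S ligand selects acetate delivery to the Re face of C4 (anti to palladium) to give 4R, the s-trans diene gives the 2E alkene, and the isolated trisubstituted alkene does not react at 25 °C; the closest known reactions are the racemic Pd(OAc)2/benzoquinone 1,4-diacetoxylation of dienes and sulfoxide–oxazoline/palladium asymmetric allylic C–H oxidation, where a carboxylate attacks a π-allyl enantioselectively.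

Step 2
Reactants: 3 4-methoxy-3-(4,4,5,5-tetramethyl-1,3,2-dioxaborolan-2-yl)benzaldehyde; 4 methyl 2-[bis(2,2,2-trifluoroethoxy)phosphoryl]acetate
Product: 5 methyl (2Z)-3-[4-methoxy-3-(4,4,5,5-tetramethyl-1,3,2-dioxaborolan-2-yl)phenyl]prop-2-enoate
Conditions: KN(SiMe3)2 (1.1 equiv), 18-crown-6 (3 equiv), THF, −78 °C
Reagents that add atoms: none
Why: Still–Gennari variant of the Horner–Wadsworth–Emmons olefination: the electron-poor phosphonate with a dissociated potassium ion eliminates from the kinetic adduct faster than it equilibrates, giving the Z enoate, and the pinacol boronate is inert to the pre-formed phosphonate anion at −78 °C.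

Step 3
Reactants: 5 methyl (2Z)-3-[4-methoxy-3-(4,4,5,5-tetramethyl-1,3,2-dioxaborolan-2-yl)phenyl]prop-2-enoate
Product: 6 (2Z)-3-[4-methoxy-3-(4,4,5,5-tetramethyl-1,3,2-dioxaborolan-2-yl)phenyl]prop-2-enoic acid
Conditions: LiOH·H2O (3 equiv), THF/H2O 3:1, 0 °C to rt, dark; then cold 1 M HCl to pH 3
Reagents that add atoms: lithium hydroxide, [Li+].[OH-]
Why: Ester saponification at room temperature does not isomerise a Z-cinnamate, and doing it before the acetate exists avoids any ester differentiation; the pinacol boronate survives brief cold acidification.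

Step 4
Reactants: 2 (2E,4R)-3,7-dimethylocta-2,6-diene-1,4-diyl diacetate; 6 (2Z)-3-[4-methoxy-3-(4,4,5,5-tetramethyl-1,3,2-dioxaborolan-2-yl)phenyl]prop-2-enoic acid
Product: 7 (2Z)-3-{3-[(2E,4R)-4-acetoxy-3,7-dimethylocta-2,6-dien-1-yl]-4-methoxyphenyl}prop-2-enoic acid (target)
Conditions: Pd(PPh3)4 (5 mol%), K2CO3 (2.5 equiv), THF/H2O 10:1, 40 °C, dark; then cold 1 M HCl to pH 3–4
Reagents that add atoms: none
Why: Suzuki–Miyaura-type allyl–aryl coupling through Tsuji–Trost ionisation: zerovalent palladium ionises the unhindered primary allylic acetate faster than the hindered secondary one, the aryl group from boron is delivered to the less substituted allyl terminus C1 with the E geometry kept, and C4 lies outside the allyl unit so its R configuration is untouched; the acid travels as its carboxylate, a poor Michael acceptor whose O-allylation is reversible.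

## Compound list

1 | (3E)-3,7-dimethylocta-1,3,6-triene, (E)-β-ocimene | C=C/C(C)=C/CC=C(C)C | starting material
2 | (2E,4R)-3,7-dimethylocta-2,6-diene-1,4-diyl diacetate | CC(=O)OC/C=C(\C)[C@@H](CC=C(C)C)OC(C)=O | intermediate
3 | 4-methoxy-3-(4,4,5,5-tetramethyl-1,3,2-dioxaborolan-2-yl)benzaldehyde | COc1ccc(C=O)cc1B1OC(C)(C)C(C)(C)O1 | starting material
4 | methyl 2-[bis(2,2,2-trifluoroethoxy)phosphoryl]acetate | COC(=O)CP(=O)(OCC(F)(F)F)OCC(F)(F)F | starting material
5 | methyl (2Z)-3-[4-methoxy-3-(4,4,5,5-tetramethyl-1,3,2-dioxaborolan-2-yl)phenyl]prop-2-enoate | COc1ccc(/C=C\C(=O)OC)cc1B1OC(C)(C)C(C)(C)O1 | intermediate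
6 | (2Z)-3-[4-methoxy-3-(4,4,5,5-tetramethyl-1,3,2-dioxaborolan-2-yl)phenyl]prop-2-enoic acid | COc1ccc(/C=C\C(=O)O)cc1B1OC(C)(C)C(C)(C)O1 | intermediate
7 | (2Z)-3-{3-[(2E,4R)-4-acetoxy-3,7-dimethylocta-2,6-dien-1-yl]-4-methoxyphenyl}prop-2-enoic acid | COc1ccc(/C=C\C(=O)O)cc1C/C=C(\C)[C@@H](CC=C(C)C)OC(C)=O | target

## Step count and risks

Total step count: 4. Longest linear sequence: 3 (steps 2, 3, 4 from 3); the branch from 1 is 2 steps (steps 1, 4).

**Step 1 (the proposed new step).** Risks: low enantioselectivity, some 1,2-diacetate or 2Z isomer, or slowing of the catalyst by the ligand.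

**Step 2.** Risks: an insufficient Z:E ratio for this electron-rich aldehyde, or attack of the base on the boronate.
Fallback, setting out from 3 and coming back at 6:
- Knoevenagel–Doebner condensation of 3 with malonic acid (pyridine, catalytic piperidine, 90 °C) gives (2E)-3-[4-methoxy-3-(4,4,5,5-tetramethyl-1,3,2-dioxaborolan-2-yl)phenyl]prop-2-enoic acid F1.
- Contra-thermodynamic E-to-Z photoisomerisation by triplet energy transfer (Ir(ppy)3 1 mol%, blue LEDs, MeCN, rt) gives a Z-enriched photostationary mixture. 6 is separated from it and the E acid is recycled.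

**Step 4.** Risks: competing ionisation of the secondary acetate (loss of ee, diarylation, elimination), O-allylation of the carboxylate, or Z-to-E drift of the acrylate.
Fallback, setting out from 2 and 3 and coming back at 7:
- 2 and 3 are coupled with Pd(PPh3)4 and K2CO3 in THF/H2O at 40 °C, with no acid or enoate present, to give (2E,4R)-1-(5-formyl-2-methoxyphenyl)-3,7-dimethylocta-2,6-dien-4-yl acetate F2.
- Still–Gennari olefination with 4 (KN(SiMe3)2, 18-crown-6, THF, −78 °C) gives methyl (2Z)-3-{3-[(2E,4R)-4-acetoxy-3,7-dimethylocta-2,6-dien-1-yl]-4-methoxyphenyl}prop-2-enoate F3.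
- LiOH in THF/MeOH/H2O removes both the methyl ester and the acetate without touching the C4–O bond, giving (2Z)-3-{3-[(2E,4R)-4-hydroxy-3,7-dimethylocta-2,6-dien-1-yl]-4-methoxyphenyl}prop-2-enoic acid F4.
- Ac2O, pyridine and DMAP, followed by stirring with aqueous NaHCO3 to hydrolyse the mixed anhydride, give 7.

Further compounds
F1 | step 2 | (2E)-3-[4-methoxy-3-(4,4,5,5-tetramethyl-1,3,2-dioxaborolan-2-yl)phenyl]prop-2-enoic acid | COc1ccc(/C=C/C(=O)O)cc1B1OC(C)(C)C(C)(C)O1
F2 | step 4 | (2E,4R)-1-(5-formyl-2-methoxyphenyl)-3,7-dimethylocta-2,6-dien-4-yl acetate | COc1ccc(C=O)cc1C/C=C(\C)[C@@H](CC=C(C)C)OC(C)=O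
F3 | step 4 | methyl (2Z)-3-{3-[(2E,4R)-4-acetoxy-3,7-dimethylocta-2,6-dien-1-yl]-4-methoxyphenyl}prop-2-enoate | COc1ccc(/C=C\C(=O)OC)cc1C/C=C(\C)[C@@H](CC=C(C)C)OC(C)=O
F4 | step 4 | (2Z)-3-{3-[(2E,4R)-4-hydroxy-3,7-dimethylocta-2,6-dien-1-yl]-4-methoxyphenyl}prop-2-enoic acid | COc1ccc(/C=C\C(=O)O)cc1C/C=C(\C)[C@H](O)CC=C(C)C
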